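A small charge of free catalyst, 15 mM in the theta run, loses speed just as a larger one does, 33 mM in the alpha run. You can read this from the target columns below.

common to all: starting material 0.20 M

|  | second substrate | coupling partner | free catalyst | remark |
|---|---|---|---|---|
| theta | 0.10 M | 0.26 M | 15 mM | run made earlier |
| alpha | 0.10 M | 0.26 M | 33 mM | run made earlier |
| flask | 0.100 M | 0.260 M | 22 mM |  |

| run | time / h | target / % | starting material / % |
|---|---|---|---|
| theta | 10.0 | 12 | 84 |
| theta | 20.0 | 17 | 76 |
| theta | 30.0 | 24 | 72 |
| theta | 40.0 | 27 | 68 |
| theta | 50.0 | 29 | 64 |
| alpha | 10.0 | 22 | 62 |
| alpha | 20.0 | 34 | 49 |
| alpha | 30.0 | 45 | 36 |
| alpha | 40.0 | 50 | 35 |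
| alpha | 50.0 | 55 | 30 |

(each reading ± 2 percentage points)

- what was read earlier has a scatter of 2 percentage points, one standard deviation
- what is bound to the catalyst counts as converted
- no earlier run changes the charge of second substrate; that part of a forecast is a guess
- no earlier run changes the charge of coupling partner; that part of a forecast is a guess

- apparent order in free catalyst when 30% of the starting material are converted (percent change of the rate of making target for one percent more free catalyst charged)
- apparent order in coupling partner when 30% of the starting material are converted (percent change of the rate of making target for one percent more coupling partner charged)
- factor on the rate of making target when 30% of the starting material are converted if second substrate is charged twice over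

Compare the target made in the first 20.0 h with that made from 30.0 h to 50.0 h. The centres of these windows lie 30.0 h apart. Theta gains 17%, then 5 percentage points, a fall by a factor 3.40. Alpha gains 34%, then 10 points, a fall by a factor 3.40. The theta figure is rough: its late gain is 5 points against a scatter of 2 points on each reading.

Now read the starting material column. At 50.0 h, alpha keeps 30% and theta 64%, so alpha has less left. So the fall looks tied to time rather than to conversion. Alpha gives a reading of 17.0 h for the clock half-life, the time in which the rate of making target halves; it carries the scatter of these readings.

My reckoning assumes that the clock is the loss of coupling partner. Theta reaches 30% conversion near 35.0 h and alpha near 7.89 h. Interpolating on logarithmic scales, I estimate that the flask gets there near 17.0 h. One percent more coupling partner should raise the rate one percent directly. It should also bring that conversion one percent sooner, which adds 0.693 percent through the clock. So I expect an order of 1.69.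

On coupling partner the forecast differs from my reckoning. It gives 1.8 (1.2 to 2.4) in free catalyst, 0.5 (0 to 1.1) in coupling partner, and a factor 1.8 (1 to 3) for doubled second substrate. Of the second number it says: “Coupling partner is a pure guess.”

The flask gives 1.8 in free catalyst, 1.7 in coupling partner and a factor 0.968 for doubled second substrate.

    starting material + free catalyst ⇌ catalyst intermediate A (K = 390 /M, k = 1.80 /M/min)
    coupling partner + catalyst intermediate A → free catalyst + target (k = 0.0110 /M/min)
    second substrate + free catalyst ⇌ catalyst intermediate B (K = 12.0 /M, k = 0.0690 /M/min)
    coupling partner + catalyst intermediate B → free catalyst + second product (k = 0.0540 /M/min)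
    coupling partner ⇌ dormant form (K = 16.0, k = 3.90 × 10⁻⁴ /min)

In the flask, catalyst intermediate A, the resting state, held 96.2% of the catalyst charged at 20.0 h, while coupling partner went to dormant form and to target. By 40.0 h the flask held 0.121 M of dormant form, more than the 0.0751 M of target. Coupling partner kept 48.1% of its 20.0 h value over the next 20.0 h, where the clock half-life, read from the rate in the earlier runs, gives 44.2%. With second substrate doubled, the time to the level, 13.7 h, stretches by a factor 1.03, or 0.356 h. The clock turns that into a factor 0.986 on the rate, and the flask gives 0.968.

The earlier runs and the new flask were computed from invented constants; the scatter is artificial.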